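**Retrosynthetic overview**

Ring B is the cyclohexane, labelled C1 (CH–Et), C2 (CH–Me), C3 (CH–Ar), C4 (CH–Me), C5 (CH–Ar) and C6 (spiro carbon); ring A is the dienone; Ar = 2,4,5-trimethoxyphenyl.
Tatanan B is cut at C1–C2 and C5–C6: a formal [4+2] spiroannulation joins a C2–C5 fragment to the two-carbon unit C1/C6, with C2 carried as C=CH2 until the last step.
Enabling feature: ring A is a cyclohexa-2,5-dienone with its C=O para to spiro C6, so it is the dearomatised form of a 4-alkylphenol. At the phenol oxidation level C1/C6 is the exocyclic C=C of a para-quinone methide, electrophilic at C1 and, after a nucleophile has added, nucleophilic at the ipso carbon C6.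
The C2–C5 fragment carries an alkenylboronate (nucleophilic C2) and a benzylic pivalate (latent electrophilic C5). C3 and C4 come from a dual-catalytic allylation of propanal, and the boronate from the vinyl group (Wacker oxidation, enol triflate, borylation).
Ring order: ring A enters aromatic (from 4-bromo-2,5-dimethoxybenzaldehyde); ring B is closed and ring A dearomatised in one operation; face-selective hydrogenation of the exocyclic methylene then sets C2.

Key step: step 10

Remark on the chemistry: the carbinol carbon that becomes C5 is carried as a mixture of epimers from step 3 on, because it is ionised when the C5–C6 bond forms; the racemic carbinols and the sulfone of the ring A series are used as such because their stereocentres are erased in steps 2 and 10.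

**Route**

Step 1
Reactants: 1 2,4,5-trimethoxybenzaldehyde; 2 vinylmagnesium bromide
Product: 3 rac-1-(2,4,5-trimethoxyphenyl)prop-2-en-1-ol
Conditions: THF, −78 → 0 °C; aq. NH4Cl
Reagents that add atoms: none
Why: Addition of a vinyl Grignard reagent to the aldehyde gives the aryl vinyl carbinol; it is made racemic on purpose because step 2 ionises this centre.

Step 2
Reactants: 3 rac-1-(2,4,5-trimethoxyphenyl)prop-2-en-1-ol; 4 propanal
Product: 5 (2R,3S)-2-methyl-3-(2,4,5-trimethoxyphenyl)pent-4-enal
Conditions: [Ir(cod)Cl]2 (cat.), 5-(dinaphtho[2,1-d:1′,2′-f][1,3,2]dioxaphosphepin-4-yl)-5H-dibenz[b,f]azepine (cat.; the enantiomer that sets 3S), (S)-2-{bis[3,5-bis(trifluoromethyl)phenyl](trimethylsilyloxy)methyl}pyrrolidine (cat.), (MeO)2P(O)OH (cat.), 1,2-dichloroethane, 25 °C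
Reagents that add atoms: none
Why: Stereodivergent dual catalysis (iridium-catalysed allylic substitution of a racemic branched allylic alcohol merged with enamine catalysis): the chiral iridium allyl complex should fix the aryl-bearing carbon (3S) and the (S)-diarylprolinol silyl ether enamine of propanal the methyl-bearing carbon (2R), each catalyst controlling its own centre, so the needed diastereomer is chosen by the pairing of catalyst enantiomers.

Step 3
Reactants: 5 (2R,3S)-2-methyl-3-(2,4,5-trimethoxyphenyl)pent-4-enal; 6 1-bromo-2,4,5-trimethoxybenzene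
Product: 9 (1RS,2R,3S)-2-methyl-1,3-bis(2,4,5-trimethoxyphenyl)pent-4-en-1-yl 2,2-dimethylpropanoate, via arylmagnesium bromide 7 (not isolated), via bromomagnesium alkoxide 8 (not isolated)
Conditions: 6, Mg, THF, 45 °C; then 5, THF, −78 °C; then t-BuCOCl, −78 → 25 °C
Reagents that add atoms: pivaloyl chloride, CC(C)(C)C(=O)Cl
Why: Grignard addition to the α-branched aldehyde at −78 °C with in situ O-acylation of the alkoxide; the carbinol centre need not be controlled, and the hindered, non-enolisable pivalate serves as protecting group through steps 4 to 6 and as leaving group in step 10.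

Step 4
Reactants: 9 (1RS,2R,3S)-2-methyl-1,3-bis(2,4,5-trimethoxyphenyl)pent-4-en-1-yl 2,2-dimethylpropanoate
Product: 10 (1RS,2R,3S)-2-methyl-4-oxo-1,3-bis(2,4,5-trimethoxyphenyl)pentyl 2,2-dimethylpropanoate
Conditions: PdCl2 (cat.), CuCl (cat.), O2 (1 atm), DMF/H2O (7:1), 25 °C
Reagents that add atoms: water, O
Why: Tsuji–Wacker oxidation: Markovnikov hydroxypalladation of the terminal alkene and β-hydride elimination should give the methyl ketone (the future C2 with its methylene carbon), and the acylated carbinol cannot cyclise onto the activated alkene.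

Step 5
Reactants: 10 (1RS,2R,3S)-2-methyl-4-oxo-1,3-bis(2,4,5-trimethoxyphenyl)pentyl 2,2-dimethylpropanoate
Product: 11 (1RS,2R,3S)-2-methyl-4-[(trifluoromethanesulfonyl)oxy]-1,3-bis(2,4,5-trimethoxyphenyl)pent-4-en-1-yl 2,2-dimethylpropanoate
Conditions: KN(SiMe3)2, THF, −78 °C; then PhNTf2, −78 → 0 °C
Reagents that add atoms: N-phenylbis(trifluoromethanesulfonimide), O=S(=O)(N(c1ccccc1)S(=O)(=O)C(F)(F)F)C(F)(F)F
Why: Kinetic deprotonation at the unhindered methyl group (the tertiary benzylic α-hydrogen is shielded by the aryl group and the branched neighbour) and O-triflation of the terminal enolate should give the 1,1-disubstituted enol triflate with the adjacent stereocentre untouched.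

Step 6
Reactants: 11 (1RS,2R,3S)-2-methyl-4-[(trifluoromethanesulfonyl)oxy]-1,3-bis(2,4,5-trimethoxyphenyl)pent-4-en-1-yl 2,2-dimethylpropanoate
Product: 12 (1RS,2R,3R)-2-methyl-4-(4,4,5,5-tetramethyl-1,3,2-dioxaborolan-2-yl)-1,3-bis(2,4,5-trimethoxyphenyl)pent-4-en-1-yl 2,2-dimethylpropanoate (same spatial arrangement as 11; only the descriptor changes)
Conditions: bis(pinacolato)diboron, PdCl2(PPh3)2 (cat.), PPh3, PhOK, toluene, 50 °C
Reagents that add atoms: bis(pinacolato)diboron, CC1(C)OB(OC1(C)C)B1OC(C)(C)C(C)(C)O1
Why: Miyaura borylation of an alkenyl triflate (oxidative addition to zerovalent palladium, transmetalation from the phenoxide-activated diboron, reductive elimination); the hindered secondary pivalate should not be attacked by the triphenylphosphine catalyst or the base at 50 °C.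

Step 7
Reactants: 13 4-bromo-2,5-dimethoxybenzaldehyde; 14 ethylmagnesium bromide
Product: 15 rac-1-(4-bromo-2,5-dimethoxyphenyl)propan-1-ol
Conditions: THF, 0 °C; aq. NH4Cl
Reagents that add atoms: none
Why: Grignard addition installs the ethyl group of C1; the carbinol is racemic because step 10 passes through the planar quinone methide.

Step 8
Reactants: 15 rac-1-(4-bromo-2,5-dimethoxyphenyl)propan-1-ol
Product: 16 rac-4-(1-hydroxypropyl)-2,5-dimethoxyphenol
Conditions: Pd2(dba)3 (cat.), 2-di-tert-butylphosphino-2′,4′,6′-triisopropylbiphenyl (cat.), KOH, 1,4-dioxane/H2O, 100 °C; then aq. HCl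
Reagents that add atoms: potassium hydroxide, [K+].[OH-]
Why: Palladium-catalysed hydroxylation of an aryl bromide with hydroxide (the bulky biaryl phosphine promotes C–O reductive elimination) unveils the para-phenol needed for quinone methide formation.

Step 9
Reactants: 16 rac-4-(1-hydroxypropyl)-2,5-dimethoxyphenol
Product: 17 rac-4-[1-(benzenesulfonyl)propyl]-2,5-dimethoxyphenol
Conditions: PhSO2Na, HCO2H/H2O, 25 °C
Reagents that add atoms: sodium benzenesulfinate, [Na+].[O-]S(=O)c1ccccc1
Why: Acid ionises the para-hydroxybenzylic alcohol and benzenesulfinate traps the cation at sulfur, giving a stable sulfone from which base regenerates the quinone methide by 1,6-elimination.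

Step 10
Reactants: 12 (1RS,2R,3R)-2-methyl-4-(4,4,5,5-tetramethyl-1,3,2-dioxaborolan-2-yl)-1,3-bis(2,4,5-trimethoxyphenyl)pent-4-en-1-yl 2,2-dimethylpropanoate; 17 rac-4-[1-(benzenesulfonyl)propyl]-2,5-dimethoxyphenol
Product: 20 (6S,7R,9R,10R,11R)-7-ethyl-1,4-dimethoxy-10-methyl-8-methylidene-9,11-bis(2,4,5-trimethoxyphenyl)spiro[5.5]undeca-1,4-dien-3-one, via quinone methide 18 (not isolated), via phenol pivalate 19 (not isolated)
Conditions: [RhCl(C2H4)2]2 (cat.), 2,5-diphenylbicyclo[2.2.2]octa-2,5-diene (cat.; the enantiomer that sets 5R in 19), K3PO4, 1,4-dioxane/H2O (10:1), 30 °C, then 80 °C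
Reagents that add atoms: none
Why: Proposed new method: base frees the para-quinone methide 18 from sulfone 17, the alkenylrhodium species formed by transmetalation from 12 adds 1,6 to its exocyclic carbon (C1–C2 bond) to give the phenolate of 19, and on warming this phenolate displaces the ionising 2,4,5-trimethoxybenzylic pivalate through its para carbon (C5–C6 bond), which dearomatises ring A to the dienone. The closest known reaction types are the rhodium/chiral diene-catalysed enantioselective 1,6-addition of organoboron reagents to para-quinone methides and the 1,6-addition/dearomative alkylation spiroannulations of para-quinone methides with reagents that carry both a nucleophilic and an electrophilic carbon, here joined in one flask and extended to a δ-alkyl quinone methide made in situ. Ring B closes by a 6-exo-tet C-alkylation of the phenolate ipso carbon through a chair transition state. C1 should be set by the chiral diene on rhodium (catalyst control on the achiral quinone methide), C5 by the chair in which the C1 ethyl, C3 aryl, C4 methyl and the C5 aryl are all equatorial (both carbinol epimers converge because the centre is planar when the bond forms), and C6 by the rotamer of ring A that turns its unsubstituted CH= arm axial and its methoxy-bearing arm equatorial, away from the underside of ring B. The step needs C-alkylation at the para carbon rather than at oxygen, at an ortho carbon or by the C3 aryl ring (indane formation): O- and ortho-attack would need bridged medium rings, and under basic conditions only the phenolate, not a neutral trimethoxyarene or the alkene, should be nucleophilic enough to capture the benzylic electrophile.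

Step 11
Reactants: 20 (6S,7R,9R,10R,11R)-7-ethyl-1,4-dimethoxy-10-methyl-8-methylidene-9,11-bis(2,4,5-trimethoxyphenyl)spiro[5.5]undeca-1,4-dien-3-one
Product: 21 tatanan B, (6S,7R,8S,9S,10R,11R)-7-ethyl-1,4-dimethoxy-8,10-dimethyl-9,11-bis(2,4,5-trimethoxyphenyl)spiro[5.5]undeca-1,4-dien-3-one
Conditions: H2 (3 atm), RhCl(PPh3)3 (cat.), benzene/EtOH (1:1), 25 °C
Reagents that add atoms: none
Why: Homogeneous hydrogenation with RhCl(PPh3)3 should reduce the 1,1-disubstituted exocyclic alkene and leave the two trisubstituted, oxygen-bearing dienone alkenes; syn delivery of hydrogen from the face opposite the axial CH= arm of ring A and the downward-tilted equatorial ethyl and aryl neighbours places the new methyl axial and cis to both neighbours (8S), as in tatanan B.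

**Compound list**

1 | 2,4,5-trimethoxybenzaldehyde | O=Cc1cc(OC)c(OC)cc1OC | starting material
2 | vinylmagnesium bromide | C=C[Mg]Br | starting material
3 | rac-1-(2,4,5-trimethoxyphenyl)prop-2-en-1-ol | C=CC(O)c1cc(OC)c(OC)cc1OC | intermediate
4 | propanal | CCC=O | starting material
5 | (2R,3S)-2-methyl-3-(2,4,5-trimethoxyphenyl)pent-4-enal | C=C[C@H](c1cc(OC)c(OC)cc1OC)[C@@H](C)C=O | intermediate
6 | 1-bromo-2,4,5-trimethoxybenzene | Brc1cc(OC)c(OC)cc1OC | starting material
7 | (2,4,5-trimethoxyphenyl)magnesium bromide | Br[Mg]c1cc(OC)c(OC)cc1OC | intermediate (not isolated)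
8 | bromomagnesium (1RS,2R,3S)-2-methyl-1,3-bis(2,4,5-trimethoxyphenyl)pent-4-en-1-olate | C=C[C@H](c1cc(OC)c(OC)cc1OC)[C@@H](C)C(O[Mg]Br)c1cc(OC)c(OC)cc1OC | intermediate (not isolated)
9 | (1RS,2R,3S)-2-methyl-1,3-bis(2,4,5-trimethoxyphenyl)pent-4-en-1-yl 2,2-dimethylpropanoate | C=C[C@H](c1cc(OC)c(OC)cc1OC)[C@@H](C)C(OC(=O)C(C)(C)C)c1cc(OC)c(OC)cc1OC | intermediate
10 | (1RS,2R,3S)-2-methyl-4-oxo-1,3-bis(2,4,5-trimethoxyphenyl)pentyl 2,2-dimethylpropanoate | CC(=O)[C@H](c1cc(OC)c(OC)cc1OC)[C@@H](C)C(OC(=O)C(C)(C)C)c1cc(OC)c(OC)cc1OC | intermediate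
11 | (1RS,2R,3S)-2-methyl-4-[(trifluoromethanesulfonyl)oxy]-1,3-bis(2,4,5-trimethoxyphenyl)pent-4-en-1-yl 2,2-dimethylpropanoate | C=C(OS(=O)(=O)C(F)(F)F)[C@H](c1cc(OC)c(OC)cc1OC)[C@@H](C)C(OC(=O)C(C)(C)C)c1cc(OC)c(OC)cc1OC | intermediate
12 | (1RS,2R,3R)-2-methyl-4-(4,4,5,5-tetramethyl-1,3,2-dioxaborolan-2-yl)-1,3-bis(2,4,5-trimethoxyphenyl)pent-4-en-1-yl 2,2-dimethylpropanoate | C=C(B1OC(C)(C)C(C)(C)O1)[C@H](c1cc(OC)c(OC)cc1OC)[C@@H](C)C(OC(=O)C(C)(C)C)c1cc(OC)c(OC)cc1OC | intermediate
13 | 4-bromo-2,5-dimethoxybenzaldehyde | O=Cc1cc(OC)c(Br)cc1OC | starting material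
14 | ethylmagnesium bromide | CC[Mg]Br | starting material
15 | rac-1-(4-bromo-2,5-dimethoxyphenyl)propan-1-ol | CCC(O)c1cc(OC)c(Br)cc1OC | intermediate
16 | rac-4-(1-hydroxypropyl)-2,5-dimethoxyphenol | CCC(O)c1cc(OC)c(O)cc1OC | intermediate
17 | rac-4-[1-(benzenesulfonyl)propyl]-2,5-dimethoxyphenol | CCC(c1cc(OC)c(O)cc1OC)S(=O)(=O)c1ccccc1 | intermediate
18 | (4E)-2,5-dimethoxy-4-propylidenecyclohexa-2,5-dien-1-one | CC/C=C1\C=C(OC)C(=O)C=C1OC | intermediate (not isolated)
19 | (1RS,2R,3R,5R)-5-(4-hydroxy-2,5-dimethoxyphenyl)-2-methyl-4-methylidene-1,3-bis(2,4,5-trimethoxyphenyl)heptyl 2,2-dimethylpropanoate | CC[C@@H](c1cc(OC)c(O)cc1OC)C(=C)[C@H](c1cc(OC)c(OC)cc1OC)[C@@H](C)C(OC(=O)C(C)(C)C)c1cc(OC)c(OC)cc1OC | intermediate (not isolated)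
20 | (6S,7R,9R,10R,11R)-7-ethyl-1,4-dimethoxy-10-methyl-8-methylidene-9,11-bis(2,4,5-trimethoxyphenyl)spiro[5.5]undeca-1,4-dien-3-one | CC[C@@H]1C(=C)[C@H](c2cc(OC)c(OC)cc2OC)[C@@H](C)[C@H](c2cc(OC)c(OC)cc2OC)[C@]12C=C(OC)C(=O)C=C2OC | intermediate
21 | tatanan B, (6S,7R,8S,9S,10R,11R)-7-ethyl-1,4-dimethoxy-8,10-dimethyl-9,11-bis(2,4,5-trimethoxyphenyl)spiro[5.5]undeca-1,4-dien-3-one | CC[C@@H]1[C@H](C)[C@H](c2cc(OC)c(OC)cc2OC)[C@@H](C)[C@H](c2cc(OC)c(OC)cc2OC)[C@]12C=C(OC)C(=O)C=C2OC | target

**Step count and risks**

Total step count: 11. Longest linear sequence: 8 steps (steps 1 to 6, 10 and 11).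

The three steps most likely to fail:

1. Step 10 (Proposed new method). What may go wrong:
   - tautomerisation of the δ-ethyl quinone methide to the 4-propenylphenol before the hindered alkenylrhodium species adds;
   - weak facial selectivity at C1 when the chiral catalyst meets the chiral nucleophile;
   - premature ionisation of the pivalate with cyclisation onto the C3 aryl ring;
   - closure through the other rotamer of ring A (C6 epimer).

   The fallback uses known chemistry, sets out from 12 and 16 and returns to the route at 20. Bromodeboronation (CuBr2, MeOH/H2O, 80 °C) should turn 12 into the alkenyl bromide F1. Compound 16 is silylated at the phenol oxygen (t-BuMe2SiCl, imidazole, DMF, 0 °C) to the silyl ether alcohol F2 and converted with SOCl2/pyridine into the benzylic chloride F3, used crude. A nickel-catalysed enantioselective reductive cross-coupling of racemic F3 with F1 (NiCl2(dme), chiral bis(oxazoline) ligand, Mn, NaI, N,N-dimethylacetamide, 0 °C) is a known stereoconvergent union of secondary benzylic chlorides with alkenyl bromides. It should give the coupled aryl silyl ether F4 with C1 set by the ligand. Bu4NF in THF then frees the phenoxide, which on warming closes ring B by the same para C-alkylation (fluoride-triggered alkylative dearomatisation) to give 20.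

2. Step 11. What may go wrong: loss of chemoselectivity (reduction of a dienone alkene) or delivery of hydrogen to the wrong face of the exocyclic alkene.

   The fallback sets out from 19 and returns at 21. Step 10 is stopped after the 30 °C stage and acidified so that 19 is isolated. Iridium-catalysed asymmetric hydrogenation of its unfunctionalised 1,1-disubstituted alkene (a cationic iridium phosphino-oxazoline complex, [Ir(cod)(P,N-ligand)]B[3,5-(CF3)2C6H3]4, H2, CH2Cl2) sets C2 under catalyst control and should give the saturated phenol pivalate F5. Heating F5 with Cs2CO3 in DMF then closes ring B with dearomatisation and gives 21 directly, so no alkene has to be reduced next to the dienone.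

3. Step 5. What may go wrong: enolisation towards the benzylic carbon, which would erode the C3 configuration or lead to the internal enol triflate.

   The fallback sets out from 9 and returns at 12, bypassing the ketone. Lemieux–Johnson cleavage of the vinyl group (OsO4 cat., NaIO4, 2,6-lutidine, dioxane/H2O) gives the α-aryl aldehyde F6. Homologation at 0 °C with the Ohira–Bestmann reagent (K2CO3, MeOH) gives the terminal alkyne F7. Copper-catalysed α-selective protoboration (CuCl, N-aryl N-heterocyclic carbene ligand, NaOt-Bu, bis(pinacolato)diboron, MeOH) places boron on the internal carbon and gives 12 without a ketone enolate.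

Further compounds
F1 | step 10 | (1RS,2R,3S)-4-bromo-2-methyl-1,3-bis(2,4,5-trimethoxyphenyl)pent-4-en-1-yl 2,2-dimethylpropanoate | C=C(Br)[C@H](c1cc(OC)c(OC)cc1OC)[C@@H](C)C(OC(=O)C(C)(C)C)c1cc(OC)c(OC)cc1OC
F2 | step 10 | rac-1-[4-(tert-butyldimethylsilyloxy)-2,5-dimethoxyphenyl]propan-1-ol | CCC(O)c1cc(OC)c(O[Si](C)(C)C(C)(C)C)cc1OC
F3 | step 10 | rac-tert-butyl[4-(1-chloropropyl)-2,5-dimethoxyphenoxy]dimethylsilane | CCC(Cl)c1cc(OC)c(O[Si](C)(C)C(C)(C)C)cc1OC
F4 | step 10 | (1RS,2R,3R,5R)-5-[4-(tert-butyldimethylsilyloxy)-2,5-dimethoxyphenyl]-2-methyl-4-methylidene-1,3-bis(2,4,5-trimethoxyphenyl)heptyl 2,2-dimethylpropanoate | CC[C@@H](c1cc(OC)c(O[Si](C)(C)C(C)(C)C)cc1OC)C(=C)[C@H](c1cc(OC)c(OC)cc1OC)[C@@H](C)C(OC(=O)C(C)(C)C)c1cc(OC)c(OC)cc1OC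
F5 | step 11 | (1RS,2R,3S,4S,5R)-5-(4-hydroxy-2,5-dimethoxyphenyl)-2,4-dimethyl-1,3-bis(2,4,5-trimethoxyphenyl)heptyl 2,2-dimethylpropanoate | CC[C@@H](c1cc(OC)c(O)cc1OC)[C@H](C)[C@H](c1cc(OC)c(OC)cc1OC)[C@@H](C)C(OC(=O)C(C)(C)C)c1cc(OC)c(OC)cc1OC
F6 | step 5 | (1RS,2R,3S)-2-methyl-4-oxo-1,3-bis(2,4,5-trimethoxyphenyl)butyl 2,2-dimethylpropanoate | O=C[C@H](c1cc(OC)c(OC)cc1OC)[C@@H](C)C(OC(=O)C(C)(C)C)c1cc(OC)c(OC)cc1OC
F7 | step 5 | (1RS,2R,3R)-2-methyl-1,3-bis(2,4,5-trimethoxyphenyl)pent-4-yn-1-yl 2,2-dimethylpropanoate | C#C[C@H](c1cc(OC)c(OC)cc1OC)[C@@H](C)C(OC(=O)C(C)(C)C)c1cc(OC)c(OC)cc1OC
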